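1. Count the charge: in this closed flask, every part of substrate lost still stands in some form. Start from the runs and the questions.

all flasks: substrate 0.040 M

| flask | reagent | temperature | remark | time |
|---|---|---|---|---|
| red | 4 equiv | 90 °C | run made earlier |  |
| theta | 2.00 equiv | 90 °C |  | 1.5 h |
| delta | 2.00 equiv | 65 °C |  | 1.5 h |
| beta | 2.00 equiv | 115 °C |  | 1.5 h |
| zeta | 2.00 equiv | 40 °C |  | 1.5 h |

red run (percent of the substrate charged)

| time / min | double product / % | substrate / % |
|---|---|---|
| 0.667 | 0.9 | 95.3 |
| 2.00 | 2.9 | 86.4 |
| 3.00 | 1.4 | 79.1 |
| 5.00 | 7.0 | 67.5 |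
| 6.00 | 9.7 | 64.0 |
| 10.0 | 18.7 | 44.5 |

(scatter of a reading: 1 percentage point)

- the numbers in the tables scatter by 1 percentage point (one standard deviation)
- the earlier runs do not show what temperature does; that part of a forecast is a guess

- which flask leads in amount of double product, in percent of the substrate charged ("all alike" within 1.5 percentage points) (theta / delta / beta / zeta / all alike)
- how much double product is there at the end, in percent of the substrate charged: theta
- how much double product is there at the end, in percent of the substrate charged: delta
- how much double product is there at the end, in percent of the substrate charged: beta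
- how much double product is there at the end, in percent of the substrate charged: zeta

2. Compare two amounts in red at its last reading: substrate lost, 55.5 % of the charge, and double product gained, 18.7 %. The remaining 37 percentage points stood in forms nobody read.

3. Divide the second by the first. This gives the catch, double product gained per substrate lost (the selectivity on substrate lost) 33.7 %. It is a reading at one time, and a rough one: at 5.00 min it read lower, 21.5 %.

4. Reckon the loss in theta. Red's substrate fell at 0.0810 min⁻¹. Theta has half the reagent, so take 0.0405 min⁻¹, holding reagent at its charge as a rough step. Over 1.5 h, theta loses 97.4 %.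

5. Multiply, carrying red's last catch over to theta as a guess: my theta figure is 32.8 %. Suppose heat leaves the catch unchanged, which is a guess. Give beta the whole charge lost, and it ends near 33.7 %, close to theta. I have no figure for delta or zeta.

6. Set the forecast beside this: beta leads, with theta 56 %, delta 15 %, beta 85 % and zeta 1 %. Its theta figure stands above mine. On heat it says: “Temperature is a guess”.

7. Read the flasks: theta leads, with theta 32.5 %, delta 9.94 %, beta 29.3 % and zeta 0.448 %. Theta lost 92.5 % of its substrate, a catch of 35.1 %.

    substrate + reagent → mono adduct (k = 0.00747 L mol⁻¹ s⁻¹, Ea = 91.0 kJ mol⁻¹)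
    reagent + mono adduct → double product (k = 0.0184 L mol⁻¹ s⁻¹, Ea = 55.0 kJ mol⁻¹)
    reagent + double product → tris adduct (k = 0.00101 L mol⁻¹ s⁻¹, Ea = 65.0 kJ mol⁻¹)
    double product ⇌ isomer of the product (K = 0.113, k = 7.49 × 10⁻⁴ s⁻¹, Ea = 116 kJ mol⁻¹, ΔH = −46.0 kJ mol⁻¹)
    substrate + mono adduct → side product (k = 0.0381 L mol⁻¹ s⁻¹, Ea = 68.0 kJ mol⁻¹)
    2 substrate → homo dimer (k = 1.83 × 10⁻⁶ L mol⁻¹ s⁻¹, Ea = 98.0 kJ mol⁻¹)
    (constants at 90 °C)

8. Reckon the neighbour flask, which is theta with 0.010 M of substrate, a quarter of theta's, with equivalents and time held. Reagent strength falls with it, so the substrate's rate takes the same quarter. The loss comes to 59.8 % and double product to 20.2 %. The neighbour flask lost 59.2 % of its substrate and holds 15.7 % of double product.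

(All runs were generated by integration for substances that don't exist, noise included.)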